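**Plan**

1. Cembrane numbering: C1 carries C15 (CMe2OAc); the ring runs C2, Z-C3=C4(Me), C5, C6, oxirane C7–C8(Me), C9, C10(OAc), E-C11=C12(Me), C13, C14. The retrosynthesis cuts C10–C11 (ring opening), then C5–C6, then C3=C4.
2. Enabling feature: C5 and the oxygen on C15 lie on the same side of the Z-C3=C4 bond, so an ester link between them completes a seven-membered ring (O, C5, C4, C3, C2, C1, C15) that can only hold a cis olefin. C1, C15, C2, C3, C14, C13 and C12 are the carbons of (R)-α-terpineol.
3. Forward, fragment A: silylated terpineol is ozonised; the aldehyde becomes the C2–C3 allyl group and the methyl ketone the E-C11 iodoalkene. Methacryloylation and ring-closing metathesis give the lactone, and hydride opens it to the Z-allylic C5 alcohol and the C15 carbinol.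
4. Fragment B (C6–C10): anhydromevalonolactone, whose ring fixes the Z-C7=C8 olefin, is opened, reduced, epoxidised and oxidised to the C6 epoxy aldehyde. Wittig union and diimide saturation make C5–C6, and the 14-membered ring closes at C10–C11 by NiCl2/CrCl2 coupling.
5. Stereochemistry: C1 from terpineol; C7 and C8 from tartrate-controlled epoxidation; C10 from oxazaborolidine-controlled enone reduction; Z-C3=C4 from the lactone ring; E-C11=C12 from syn carboalumination.

Key step: step 7

Remark: (R)-(+)-α-terpineol is assumed to be available in enantiomerically pure form; the cembrane numbering of line 1 is used for all intermediates.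

**Route**

Step 1
Reactants: 1 (R)-(+)-α-terpineol
Product: 2 (R)-α-terpinyl triethylsilyl ether
Conditions: Et3SiOTf, 2,6-lutidine, CH2Cl2, −78 → 0 °C
Reagents that add atoms: triethylsilyl trifluoromethanesulfonate, CC[Si](CC)(CC)OS(=O)(=O)C(F)(F)F
Why: Silyl triflate/lutidine silylation is the standard way to cap a hindered tertiary alcohol, and the ether keeps the C15 hydroxyl from trapping the C3 aldehyde of step 2 as a lactol and from consuming the bases of steps 4 and 5.

Step 2
Reactants: 2
Product: 4 keto aldehyde (3R)-6-oxo-3-[2-(triethylsilyloxy)propan-2-yl]heptanal, via ozonide 3 (not isolated)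
Conditions: O3, CH2Cl2, −78 °C; then Me2S, −78 °C → rt
Reagents that add atoms: ozone, [O-][O+]=O
Why: Ozonolysis with reductive work-up (Criegee mechanism) cleaves the only olefin of 2 into the C3 aldehyde and the C12 methyl ketone without touching the C1 stereocenter.

Step 3
Reactants: 4
Product: 5 (5R)-5-[2-(triethylsilyloxy)propan-2-yl]oct-7-en-2-one
Conditions: CH2I2, Zn, Ti(OiPr)4, THF, rt
Reagents that add atoms: diiodomethane, C(I)I
Why: Takai-type methylenation with the CH2I2/Zn/Ti(OiPr)4 reagent is non-basic and selective for aldehydes over ketones, so only C3 should become the terminal vinyl group and the 1,6-dicarbonyl compound is not exposed to aldol conditions.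

Step 4
Reactants: 5
Product: 8 enyne triethyl({2-[(4R)-oct-1-en-7-yn-4-yl]propan-2-yl}oxy)silane, via lithium enolate 6 (not isolated), via enol phosphate 7 (not isolated)
Conditions: LiN(iPr)2 (1.1 equiv), THF, −78 °C; ClP(O)(OEt)2, −78 °C → rt; LiN(iPr)2 (2.4 equiv), −78 °C → rt
Reagents that add atoms: none
Why: Kinetic deprotonation at the methyl group, O-phosphorylation and base-induced E2 elimination of the enol phosphate is the established one-pot conversion of a methyl ketone into a terminal alkyne, here turning C12 and its former methyl carbon into the C12≡C11 unit.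

Step 5
Reactants: 8
Product: 11 (3R,6E)-7-iodo-2,6-dimethyl-3-(prop-2-en-1-yl)hept-6-en-2-ol, via alkenylalane 9 (not isolated), via silyl ether iodide 10 (not isolated)
Conditions: Me3Al, Cp2ZrCl2 (0.25 equiv), CH2Cl2, 0 °C → rt; I2, THF, −30 → 0 °C; then 1 M HCl, MeOH, rt
Reagents that add atoms: trimethylaluminium, C[Al](C)C; iodine, [I][I]
Why: Negishi carboalumination (Cp2ZrCl2-catalysed) adds methyl and aluminium syn across the terminal alkyne with methyl on the internal carbon, iodinolysis of the C–Al bond with retention gives the E iodoalkene, and acid methanolysis then frees the tertiary alcohol, the monosubstituted alkene being far slower in carbometalation than the alkyne.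

Step 6
Reactants: 11; 12 methacryloyl chloride
Product: 13 (3R,6E)-7-iodo-2,6-dimethyl-3-(prop-2-en-1-yl)hept-6-en-2-yl 2-methylprop-2-enoate
Conditions: Et3N, DMAP (0.2 equiv), CH2Cl2, 0 → 40 °C
Reagents that add atoms: none
Why: DMAP-catalysed acylation with the acid chloride is the usual route to tertiary methacrylates and attaches C4, C5 and the C4 methyl group through the C15 oxygen.

Step 7
Reactants: 13
Product: 14 lactone (6R)-6-[(3E)-4-iodo-3-methylbut-3-en-1-yl]-3,7,7-trimethyl-6,7-dihydrooxepin-2(5H)-one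
Conditions: second-generation Grubbs catalyst (H2IMes)(PCy3)Cl2Ru=CHPh (10 mol %), 1,4-benzoquinone (10 mol %), toluene (0.005 M), 80 °C, Ar sparge
Reagents that add atoms: none
Why: The ruthenium benzylidene should load on the monosubstituted allyl terminus (C3), form a ruthenacyclobutane with the 1,1-disubstituted methacrylate olefin by [2+2] cycloaddition and collapse by retro-[2+2], giving the C3=C4 bond and ethylene. The closest known reaction type is ring-closing metathesis of acrylate and methacrylate esters of unsaturated alcohols to α,β-unsaturated lactones with N-heterocyclic carbene ruthenium catalysts. The ring closes by olefin metathesis as a seven-membered oxepinone made of O, C5, C4, C3, C2, C1 and C15, with the new double bond inside the ring. No stereocenter is formed and C1 is a spectator. The step needs only the Z geometry of C3=C4, which the seven-membered ring enforces because it cannot hold a trans olefin, and chemoselectivity for the two terminal olefins, which is secured because the trisubstituted iodoalkene is too hindered to enter the catalytic cycle. The gem-dimethyl group on C15 favours the cyclisation-competent ester conformer, high dilution suppresses dimerisation through the allyl group, and benzoquinone suppresses ruthenium hydride migration of the allyl double bond.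

Step 8
Reactants: 14
Product: 15 (2Z,5R)-5-[(3E)-4-iodo-3-methylbut-3-en-1-yl]-2,6-dimethylhept-2-ene-1,6-diol
Conditions: i-Bu2AlH (4.5 equiv), CH2Cl2, −78 → 0 °C
Reagents that add atoms: none
Why: 1,2-Reduction of the unsaturated lactone by i-Bu2AlH through the lactol opens the ring to the Z-allylic C5 alcohol and the C15 carbinol, the Z geometry being carried over unchanged and the iodoalkene being inert to the hydride.

Step 9
Reactants: 15
Product: 17 {(2Z,5R)-6-hydroxy-5-[(3E)-4-iodo-3-methylbut-3-en-1-yl]-2,6-dimethylhept-2-en-1-yl}triphenylphosphonium bromide, via allylic bromide 16 (not isolated)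
Conditions: CBr4, PPh3, CH2Cl2, −20 → 0 °C; then PPh3, MeCN, rt
Reagents that add atoms: carbon tetrabromide, BrC(Br)(Br)Br; triphenylphosphine, c1ccc(cc1)P(c1ccccc1)c1ccccc1
Why: Appel bromination converts the primary allylic alcohol by SN2 on the oxyphosphonium ion without allylic transposition or loss of the Z geometry and leaves the tertiary alcohol alone, and SN2 quaternisation of triphenylphosphine by the allylic bromide should outrun cyclic ether formation.

Step 10
Reactants: 18 anhydromevalonolactone (4-methyl-5,6-dihydro-2H-pyran-2-one)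
Product: 20 tert-butyldimethylsilyl (2Z)-5-[(tert-butyldimethylsilyl)oxy]-3-methylpent-2-enoate, via lithium carboxylate 19 (not isolated)
Conditions: LiOH·H2O (1.05 equiv), THF–H2O, rt; evaporate; t-BuMe2SiCl (2.4 equiv), imidazole, DMF, rt
Reagents that add atoms: lithium hydroxide, [Li+].[OH-]; tert-butyldimethylsilyl chloride, CC(C)(C)[Si](C)(C)Cl
Why: Saponification opens the lactone at the acyl carbon without touching the ring-derived Z olefin, and silylation of both oxygens of the hydroxy carboxylate traps the open chain and distinguishes C10 (silyl ether) from C6 (silyl ester).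

Step 11
Reactants: 20
Product: 21 (2Z)-5-[(tert-butyldimethylsilyl)oxy]-3-methylpent-2-en-1-ol
Conditions: i-Bu2AlH (3 equiv), CH2Cl2, −78 → 0 °C
Reagents that add atoms: none
Why: Hydride reduction with i-Bu2AlH treats the silyl ester like an alkyl enoate and gives the allylic alcohol by 1,2-reduction while the silyl ether and the Z olefin persist.

Step 12
Reactants: 21
Product: 22 [(2S,3R)-3-{2-[(tert-butyldimethylsilyl)oxy]ethyl}-3-methyloxiran-2-yl]methanol
Conditions: Ti(OiPr)4 (0.1 equiv), L-(+)-diethyl tartrate (0.12 equiv), t-BuOOH, 4 Å molecular sieves, CH2Cl2, −20 °C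
Reagents that add atoms: tert-butyl hydroperoxide, CC(C)(C)OO
Why: Katsuki–Sharpless asymmetric epoxidation of this nerol-type Z-allylic alcohol with Ti(OiPr)4/L-(+)-diethyl tartrate delivers oxygen to the face that gives the (2S,3R)-epoxy alcohol (C7 S and C8 R of the target), the cis relation of C6 and C9 on the oxirane following from the Z olefin.

Step 13
Reactants: 22
Product: 23 (2R,3R)-3-{2-[(tert-butyldimethylsilyl)oxy]ethyl}-3-methyloxirane-2-carbaldehyde
Conditions: Dess–Martin periodinane, NaHCO3, CH2Cl2, 0 °C → rt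
Reagents that add atoms: none
Why: Buffered Dess–Martin oxidation converts 2,3-epoxy alcohols into configurationally stable epoxy aldehydes without opening the oxirane, the C7 descriptor changing only through the priority rules.

Step 14
Reactants: 17; 23
Product: 25 diene (3R,5Z)-8-[(2S,3R)-3-{2-[(tert-butyldimethylsilyl)oxy]ethyl}-3-methyloxiran-2-yl]-3-[(3E)-4-iodo-3-methylbut-3-en-1-yl]-2,6-dimethylocta-5,7-dien-2-ol (both C5=C6 isomers), via ylide 24 (not isolated)
Conditions: 17, NaN(SiMe3)2 (1.05 equiv), THF, −78 °C; then 23, −78 → −20 °C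
Reagents that add atoms: none
Why: Wittig olefination with the semi-stabilised allylic ylide joins C5 to C6 (the geometry of the new bond is irrelevant because it is saturated next), one equivalent of base suffices because the phosphonium methylene is far more acidic than the tertiary alcohol, and generating and using the ylide at −78 °C should keep C3=C4 in the Z form.

Step 15
Reactants: 25
Product: 26 (3R,5Z)-8-[(2S,3R)-3-{2-[(tert-butyldimethylsilyl)oxy]ethyl}-3-methyloxiran-2-yl]-3-[(3E)-4-iodo-3-methylbut-3-en-1-yl]-2,6-dimethyloct-5-en-2-ol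
Conditions: 2-nitrobenzenesulfonyl hydrazide, Et3N, CH2Cl2, rt
Reagents that add atoms: none
Why: Diimide reduction transfers H2 in a concerted syn fashion and is selective for the 1,2-disubstituted C5=C6 bond over the trisubstituted C3=C4 and iodo-substituted C11=C12 bonds, and unlike catalytic hydrogenation it does not cleave the allylic oxirane or the C–I bond.

Step 16
Reactants: 26
Product: 27 (3R,5Z)-8-[(2S,3R)-3-(2-hydroxyethyl)-3-methyloxiran-2-yl]-3-[(3E)-4-iodo-3-methylbut-3-en-1-yl]-2,6-dimethyloct-5-en-2-ol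
Conditions: Bu4NF, THF, 0 °C → rt
Reagents that add atoms: none
Why: Fluoride-mediated desilylation frees the primary C10 hydroxyl under conditions that leave the oxirane, the iodoalkene and the tertiary alcohol untouched.

Step 17
Reactants: 27
Product: 28 {(2R,3S)-3-[(3Z,6R)-7-hydroxy-6-[(3E)-4-iodo-3-methylbut-3-en-1-yl]-3,7-dimethyloct-3-en-1-yl]-2-methyloxiran-2-yl}acetaldehyde
Conditions: Dess–Martin periodinane, NaHCO3, CH2Cl2, 0 °C
Reagents that add atoms: none
Why: Dess–Martin oxidation converts only the primary alcohol (the tertiary one cannot react), and buffering plus direct use of the β,γ-epoxy aldehyde should avoid base-induced opening to a γ-hydroxy enal.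

Step 18
Reactants: 28
Product: 29 (1R,3Z,7S,8R,11E)-7,8-epoxycembra-3,11-diene-10,15-diol as a mixture of C10 epimers
Conditions: CrCl2 (10 equiv), NiCl2 (0.1 equiv), DMSO–THF (3:1), 0.002 M, slow addition, rt
Reagents that add atoms: none
Why: In this Nozaki–Hiyama–Kishi coupling zerovalent nickel inserts into the C–I bond and transmetalation gives an alkenyl trivalent chromium species that adds only to the aldehyde, tolerating the oxirane and the free hydroxyl and retaining the E geometry, in a ring closure that is well precedented for 14-membered cembranoids; no control at C10 is asked of this step.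

Step 19
Reactants: 29
Product: 30 (1R,3Z,7S,8R,11E)-7,8-epoxy-15-hydroxycembra-3,11-dien-10-one
Conditions: MnO2 (activated, excess), CH2Cl2, rt
Reagents that add atoms: none
Why: Allylic oxidation with MnO2 is neutral and heterogeneous, so both C10 epimers should converge on one enone without enolisation towards the β,γ-oxirane.

Step 20
Reactants: 30
Product: 31 (1R,3Z,7S,8R,10S,11E)-7,8-epoxycembra-3,11-diene-10,15-diol
Conditions: (R)-2-methyl-CBS-oxazaborolidine (0.5 equiv), catecholborane, toluene, −78 °C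
Reagents that add atoms: none
Why: In the Corey–Bakshi–Shibata reduction, with the alkenyl branch acting as the large group, the (R)-oxazaborolidine should deliver hydride to the face that gives the 10S allylic alcohol (reagent control), and catecholborane at −78 °C spares the oxirane and the olefins.

Step 21
Reactants: 31
Product: 32 target (1R,3Z,7S,8R,10S,11E)-7,8-epoxycembra-3,11-diene-10,15-diyl diacetate (CNP0282098.1)
Conditions: Ac2O, Et3N, DMAP (1 equiv), CH2Cl2, rt → 40 °C
Reagents that add atoms: acetic anhydride, CC(=O)OC(C)=O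
Why: DMAP-catalysed acetylation esterifies the secondary allylic alcohol quickly and, on gentle warming, the tertiary C15 alcohol as well, under basic conditions that do not disturb the oxirane.

**Compound list**

1 | (R)-(+)-α-terpineol, 2-[(1R)-4-methylcyclohex-3-en-1-yl]propan-2-ol | CC1=CC[C@@H](CC1)C(C)(C)O | starting material
2 | triethyl({2-[(1R)-4-methylcyclohex-3-en-1-yl]propan-2-yl}oxy)silane | CC1=CC[C@@H](CC1)C(C)(C)O[Si](CC)(CC)CC | intermediate
3 | secondary ozonide of 2 (1,2,4-trioxolane bridging the former olefin carbons) | CC12OOC(O1)C[C@@H](CC2)C(C)(C)O[Si](CC)(CC)CC | intermediate (not isolated)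
4 | (3R)-6-oxo-3-[2-(triethylsilyloxy)propan-2-yl]heptanal | O=CC[C@@H](CCC(C)=O)C(C)(C)O[Si](CC)(CC)CC | intermediate
5 | (5R)-5-[2-(triethylsilyloxy)propan-2-yl]oct-7-en-2-one | C=CC[C@@H](CCC(C)=O)C(C)(C)O[Si](CC)(CC)CC | intermediate
6 | lithium (5R)-5-[2-(triethylsilyloxy)propan-2-yl]octa-1,7-dien-2-olate | C=CC[C@@H](CCC(=C)[O-])C(C)(C)O[Si](CC)(CC)CC.[Li+] | intermediate (not isolated)
7 | diethyl (5R)-5-[2-(triethylsilyloxy)propan-2-yl]octa-1,7-dien-2-yl phosphate | C=CC[C@@H](CCC(=C)OP(=O)(OCC)OCC)C(C)(C)O[Si](CC)(CC)CC | intermediate (not isolated)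
8 | triethyl({2-[(4R)-oct-1-en-7-yn-4-yl]propan-2-yl}oxy)silane | C=CC[C@@H](CCC#C)C(C)(C)O[Si](CC)(CC)CC | intermediate
9 | dimethyl{(1E,5R)-2-methyl-5-[2-(triethylsilyloxy)propan-2-yl]octa-1,7-dien-1-yl}alane | C=CC[C@@H](CC/C(C)=C/[Al](C)C)C(C)(C)O[Si](CC)(CC)CC | intermediate (not isolated)
10 | triethyl({(3R,6E)-7-iodo-2,6-dimethyl-3-(prop-2-en-1-yl)hept-6-en-2-yl}oxy)silane | C=CC[C@@H](CC/C(C)=C/I)C(C)(C)O[Si](CC)(CC)CC | intermediate (not isolated)
11 | (3R,6E)-7-iodo-2,6-dimethyl-3-(prop-2-en-1-yl)hept-6-en-2-ol | C=CC[C@@H](CC/C(C)=C/I)C(C)(C)O | intermediate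
12 | methacryloyl chloride | CC(=C)C(=O)Cl | starting material
13 | (3R,6E)-7-iodo-2,6-dimethyl-3-(prop-2-en-1-yl)hept-6-en-2-yl 2-methylprop-2-enoate | C=CC[C@@H](CC/C(C)=C/I)C(C)(C)OC(=O)C(C)=C | intermediate
14 | (6R)-6-[(3E)-4-iodo-3-methylbut-3-en-1-yl]-3,7,7-trimethyl-6,7-dihydrooxepin-2(5H)-one | C/C(=C\I)CC[C@@H]1CC=C(C)C(=O)OC1(C)C | intermediate
15 | (2Z,5R)-5-[(3E)-4-iodo-3-methylbut-3-en-1-yl]-2,6-dimethylhept-2-ene-1,6-diol | OC/C(C)=C\C[C@@H](CC/C(C)=C/I)C(C)(C)O | intermediate
16 | (3R,5Z)-7-bromo-3-[(3E)-4-iodo-3-methylbut-3-en-1-yl]-2,6-dimethylhept-5-en-2-ol | BrC/C(C)=C\C[C@@H](CC/C(C)=C/I)C(C)(C)O | intermediate (not isolated)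
17 | {(2Z,5R)-6-hydroxy-5-[(3E)-4-iodo-3-methylbut-3-en-1-yl]-2,6-dimethylhept-2-en-1-yl}triphenylphosphonium bromide | c1ccccc1[P+](c1ccccc1)(c1ccccc1)C/C(C)=C\C[C@@H](CC/C(C)=C/I)C(C)(C)O.[Br-] | intermediate
18 | anhydromevalonolactone, 4-methyl-5,6-dihydro-2H-pyran-2-one | CC1=CC(=O)OCC1 | starting material
19 | lithium (2Z)-5-hydroxy-3-methylpent-2-enoate | [Li+].[O-]C(=O)/C=C(/C)CCO | intermediate (not isolated)
20 | tert-butyldimethylsilyl (2Z)-5-[(tert-butyldimethylsilyl)oxy]-3-methylpent-2-enoate | CC(C)(C)[Si](C)(C)OC(=O)/C=C(/C)CCO[Si](C)(C)C(C)(C)C | intermediate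
21 | (2Z)-5-[(tert-butyldimethylsilyl)oxy]-3-methylpent-2-en-1-ol | OC/C=C(/C)CCO[Si](C)(C)C(C)(C)C | intermediate
22 | [(2S,3R)-3-{2-[(tert-butyldimethylsilyl)oxy]ethyl}-3-methyloxiran-2-yl]methanol | OC[C@@H]1O[C@]1(C)CCO[Si](C)(C)C(C)(C)C | intermediate
23 | (2R,3R)-3-{2-[(tert-butyldimethylsilyl)oxy]ethyl}-3-methyloxirane-2-carbaldehyde | O=C[C@@H]1O[C@]1(C)CCO[Si](C)(C)C(C)(C)C | intermediate
24 | {(2Z,5R)-6-hydroxy-5-[(3E)-4-iodo-3-methylbut-3-en-1-yl]-2,6-dimethylhept-2-en-1-ylidene}triphenylphosphorane | c1ccccc1P(c1ccccc1)(c1ccccc1)=C/C(C)=C\C[C@@H](CC/C(C)=C/I)C(C)(C)O | intermediate (not isolated)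
25 | (3R,5Z)-8-[(2S,3R)-3-{2-[(tert-butyldimethylsilyl)oxy]ethyl}-3-methyloxiran-2-yl]-3-[(3E)-4-iodo-3-methylbut-3-en-1-yl]-2,6-dimethylocta-5,7-dien-2-ol (7E/7Z mixture) | CC(C)(C)[Si](C)(C)OCC[C@@]1(C)O[C@H]1C=C/C(C)=C\C[C@@H](CC/C(C)=C/I)C(C)(C)O | intermediate
26 | (3R,5Z)-8-[(2S,3R)-3-{2-[(tert-butyldimethylsilyl)oxy]ethyl}-3-methyloxiran-2-yl]-3-[(3E)-4-iodo-3-methylbut-3-en-1-yl]-2,6-dimethyloct-5-en-2-ol | CC(C)(C)[Si](C)(C)OCC[C@@]1(C)O[C@H]1CC/C(C)=C\C[C@@H](CC/C(C)=C/I)C(C)(C)O | intermediate
27 | (3R,5Z)-8-[(2S,3R)-3-(2-hydroxyethyl)-3-methyloxiran-2-yl]-3-[(3E)-4-iodo-3-methylbut-3-en-1-yl]-2,6-dimethyloct-5-en-2-ol | OCC[C@@]1(C)O[C@H]1CC/C(C)=C\C[C@@H](CC/C(C)=C/I)C(C)(C)O | intermediate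
28 | {(2R,3S)-3-[(3Z,6R)-7-hydroxy-6-[(3E)-4-iodo-3-methylbut-3-en-1-yl]-3,7-dimethyloct-3-en-1-yl]-2-methyloxiran-2-yl}acetaldehyde | O=CC[C@@]1(C)O[C@H]1CC/C(C)=C\C[C@@H](CC/C(C)=C/I)C(C)(C)O | intermediate
29 | (1R,3Z,7S,8R,11E)-7,8-epoxycembra-3,11-diene-10,15-diol, C10 epimer mixture | OC1/C=C(\C)CC[C@@H](C(C)(C)O)C/C=C(/C)CC[C@@H]2O[C@]2(C)C1 | intermediate
30 | (1R,3Z,7S,8R,11E)-7,8-epoxy-15-hydroxycembra-3,11-dien-10-one | O=C1/C=C(\C)CC[C@@H](C(C)(C)O)C/C=C(/C)CC[C@@H]2O[C@]2(C)C1 | intermediate
31 | (1R,3Z,7S,8R,10S,11E)-7,8-epoxycembra-3,11-diene-10,15-diol | O[C@@H]1/C=C(\C)CC[C@@H](C(C)(C)O)C/C=C(/C)CC[C@@H]2O[C@]2(C)C1 | intermediate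
32 | (1R,3Z,7S,8R,10S,11E)-7,8-epoxycembra-3,11-diene-10,15-diyl diacetate (CNP0282098.1) | CC(=O)O[C@@H]1/C=C(\C)CC[C@@H](C(C)(C)OC(C)=O)C/C=C(/C)CC[C@@H]2O[C@]2(C)C1 | target

**Step count**

Total: 21 steps. Longest linear sequence: 17 steps (steps 1–9 and 14–21); steps 10–13 build fragment B.

**Steps most likely to fail**

Step 7. Turnover at the electron-poor 1,1-disubstituted methacrylate olefin may be slow, so that dimerisation through the allyl group or migration of the allyl double bond outruns ring closure. The fallback sets the Z olefin by kinetically controlled olefination instead of by a ring. It sets out from silyl ether 10, isolated by omitting the acid methanolysis of step 5. Oxidative cleavage of its monosubstituted olefin (OsO4 cat., NaIO4, 2,6-lutidine, dioxane–H2O) should give the C3 aldehyde (3R,6E)-7-iodo-6-methyl-3-[2-(triethylsilyloxy)propan-2-yl]hept-6-enal F1. Still–Gennari olefination (methyl 2-[bis(2,2,2-trifluoroethoxy)phosphoryl]propanoate, KN(SiMe3)2, 18-crown-6, THF, −78 °C) should then give the (Z)-α-methyl enoate methyl (2Z,5R,8E)-9-iodo-2,8-dimethyl-5-[2-(triethylsilyloxy)propan-2-yl]nona-2,8-dienoate F2. Reduction with i-Bu2AlH gives the allylic alcohol (2Z,5R,8E)-9-iodo-2,8-dimethyl-5-[2-(triethylsilyloxy)propan-2-yl]nona-2,8-dien-1-ol F3, and Bu4NF removes the silyl group to return to the route at diol 15.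

Step 14. The Z geometry at C3=C4 may erode by rotation within the delocalised allylic ylide, or the ylide may react through its γ-carbon (C3). The fallback makes the C5=C6 bond by cross-metathesis, so that no carbanion is generated next to the Z olefin. It sets out from lactone 14 and aldehyde 23. One equivalent of i-Bu2AlH at −78 °C should reduce 14 to the lactol (6R)-6-[(3E)-4-iodo-3-methylbut-3-en-1-yl]-3,7,7-trimethyl-2,5,6,7-tetrahydrooxepin-2-ol F4. Methylenation with Ph3P=CH2 gives the terminal diene (3R,5Z)-3-[(3E)-4-iodo-3-methylbut-3-en-1-yl]-2,6-dimethylocta-5,7-dien-2-ol F5. The same ylide converts 23 into the vinyl oxirane tert-butyl{2-[(2R,3S)-3-ethenyl-2-methyloxiran-2-yl]ethoxy}dimethylsilane F6. Cross-metathesis of F5 with F6 using the second-generation Hoveyda–Grubbs catalyst (H2IMes)Cl2Ru=CH(C6H4-2-OiPr) should deliver diene 25, where the route resumes with step 15.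

Step 20. Facial selectivity may be poor if the conformation of the macrocycle opposes the catalyst, and the enone may enolise towards C9 with opening of the oxirane. The fallback replaces reduction by inversion and avoids the enone altogether. It sets out from the epimer mixture 29, which is separated by chromatography. The 10S epimer is 31. The 10R epimer (1R,3Z,7S,8R,10R,11E)-7,8-epoxycembra-3,11-diene-10,15-diol F7 is subjected to Mitsunobu inversion with acetic acid (PPh3, diisopropyl azodicarboxylate, toluene, 0 °C), which should give the 10S monoacetate (1R,3Z,7S,8R,10S,11E)-7,8-epoxy-15-hydroxycembra-3,11-dien-10-yl acetate F8. Both streams are acetylated under the conditions of step 21 to reach 32.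

**Further compounds**

F1 | step 7 | (3R,6E)-7-iodo-6-methyl-3-[2-(triethylsilyloxy)propan-2-yl]hept-6-enal | O=CC[C@@H](CC/C(C)=C/I)C(C)(C)O[Si](CC)(CC)CC
F2 | step 7 | methyl (2Z,5R,8E)-9-iodo-2,8-dimethyl-5-[2-(triethylsilyloxy)propan-2-yl]nona-2,8-dienoate | COC(=O)/C(C)=C\C[C@@H](CC/C(C)=C/I)C(C)(C)O[Si](CC)(CC)CC
F3 | step 7 | (2Z,5R,8E)-9-iodo-2,8-dimethyl-5-[2-(triethylsilyloxy)propan-2-yl]nona-2,8-dien-1-ol | OC/C(C)=C\C[C@@H](CC/C(C)=C/I)C(C)(C)O[Si](CC)(CC)CC
F4 | step 14 | (6R)-6-[(3E)-4-iodo-3-methylbut-3-en-1-yl]-3,7,7-trimethyl-2,5,6,7-tetrahydrooxepin-2-ol | C/C(=C\I)CC[C@@H]1CC=C(C)C(O)OC1(C)C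
F5 | step 14 | (3R,5Z)-3-[(3E)-4-iodo-3-methylbut-3-en-1-yl]-2,6-dimethylocta-5,7-dien-2-ol | C=C/C(C)=C\C[C@@H](CC/C(C)=C/I)C(C)(C)O
F6 | step 14 | tert-butyl{2-[(2R,3S)-3-ethenyl-2-methyloxiran-2-yl]ethoxy}dimethylsilane | C=C[C@@H]1O[C@]1(C)CCO[Si](C)(C)C(C)(C)C
F7 | step 20 | (1R,3Z,7S,8R,10R,11E)-7,8-epoxycembra-3,11-diene-10,15-diol | O[C@H]1/C=C(\C)CC[C@@H](C(C)(C)O)C/C=C(/C)CC[C@@H]2O[C@]2(C)C1
F8 | step 20 | (1R,3Z,7S,8R,10S,11E)-7,8-epoxy-15-hydroxycembra-3,11-dien-10-yl acetate | CC(=O)O[C@@H]1/C=C(\C)CC[C@@H](C(C)(C)O)C/C=C(/C)CC[C@@H]2O[C@]2(C)C1
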